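(All runs are calculated with made-up constants; scatter was added.)

Elm's D rises far faster than cedar's D falls: it gains 9.2% in the first 5.00 h, while cedar loses 6.4 percentage points between 1.25 d and 4.00 d. So I read the curve with two clocks, one of hours and one of days.

the same everywhere: J 1.5 M
- elm: E 1 equiv; G 0.75 M; the very flask that is asked about, followed so far
- cedar: E 1.5 equiv; G 0.75 M; run made earlier
- flask: E 1.00 equiv; G 0.750 M; time 4.0 d

elm run (percent of the J charged)

| time / h | D / % |
|---|---|
| 5.00 | 9.2 |
| 10.0 | 13.8 |
| 15.0 | 15.3 |
| 20.0 | 16.6 |

cedar run (percent of the J charged)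

| time / d | D / % |
|---|---|
| 0.500 | 20.3 |
| 1.25 | 22.9 |
| 2.50 | 19.1 |
| 4.00 | 16.5 |

(standard deviation of a reading: 0.3 percentage points)

- amount of D in percent of the J charged, at 5.0 h, 25 h and 4.0 d



I start with elm's clock of hours. In steps of 5.00 h, elm gains 9.2%, then 4.6 points, 1.5 points and 1.3 points, so the knee lies near 10.0 h. For 5.0 h I keep the reading. For 25 h I add half of the last gain to the last reading, which puts the crest at about 17.2%.

Past the crest I need the clock of days, and cedar shows it. I call it the fade half-life: the time in which D, past its crest, would halve at the pace read between cedar's highest and last readings, 5.82 d. From 25 h to 4.0 d is 0.508 of these half-lives, so, taking cedar's pace over to elm although cedar holds 1.5 equiv of E against elm's 1 equiv, I expect elm's curve to stand at 12.1% at 4.0 d.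

The forecast gives 9.2%, 17.2% and 11.5%, expecting that “a slow side reaction, probably G consuming E, pulls D back down”. My last point stands higher than its last point.

The flask gives 8.83%, 16.6% and 12.5%, and the forecast holds within its margin.

    J + E ⇌ D (K = 0.250 L mol⁻¹, k = 4.50 × 10⁻⁶ L mol⁻¹ s⁻¹)
    J + G → L (k = 5.10 × 10⁻⁶ L mol⁻¹ s⁻¹)
    D ⇌ X (K = 0.850, k = 2.40 × 10⁻⁶ s⁻¹)

In this flask J + E ⇌ D runs beside J + G → L, and at 0.973 d D is still made 1.27 times faster than it is used up, each step taken net. By 4.00 d, [G] has sunk to 23.0% of its charge, while the flask holds L at 38.5% and X at 7.40% of the J charged, which the three numbers asked for do not show. This flask's own fade half-life from 25 h to 4.0 d is 7.23 d, longer than the 5.82 d from cedar. Carried back onto cedar, 5.82 d gives 19.7% at 2.50 d, above the reading of 19.1%.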